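The numbers in the tables were generated by integration on assumed constants; scatter was added.

Late on, the limit in autumn and noon is the coupling partner, the limiting reagent: its charge of 0.760 M is less than the two substrates together, so it can cover at most a fraction 0.500 of the pair. Autumn and noon share one recipe and differ in stopping time, so I ask what excess belongs to each point on the way to that ceiling.

common to all: free catalyst 3.8 mM
- gamma: left-handed substrate 0.38 M; right-handed substrate 0.38 M; coupling partner 0.76 M; protic impurity 0.038 M; run made earlier
- autumn: left-handed substrate 0.76 M; right-handed substrate 0.76 M; coupling partner 0.760 M; protic impurity 0.0380 M; time 4.0 h
- noon: left-handed substrate 0.76 M; right-handed substrate 0.76 M; coupling partner 0.760 M; protic impurity 0.0380 M; time 6.0 h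

gamma run (percent of the left-handed substrate and right-handed substrate together charged)

| time / min | left-handed product / % | right-handed product / % | left-handed substrate / % |
|---|---|---|---|
| 6.00 | 1.1 | 0.6 | 48.3 |
| 20.0 | 3.0 | 1.7 | 46.9 |
| 30.0 | 5.0 | 2.9 | 45.5 |
| 50.0 | 7.0 | 4.1 | 42.5 |
| 80.0 | 10.5 | 5.2 | 39.2 |

(readings scatter by 0.3 percentage points)

* the flask that ends with the higher excess of left-handed product over right-handed product in the product, or "neither" when 2 percentage points or less lies between them (autumn / noon / neither)
* excess of left-handed product over right-handed product in the product at the end, autumn
* excess of left-handed product over right-handed product in the product at the end, noon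

- free catalyst is single-handed; left-handed substrate and right-handed substrate are mirror images of each other, charged as a racemate, each of them at the stated concentration
- the earlier runs were read with a standard deviation of 0.3 percentage points
- an excess is below zero if the other one leads

I freeze one quantity: s, the selectivity factor, the rate constant of the left-handed substrate over that of the right-handed one. Both substrates meet the same catalyst and partner, so if a fraction q of the right-handed substrate is left, the left-handed fraction is r, q raised to the power s, whatever the catalyst does meanwhile. Gamma's product readings, summed, stand in the ratio 1.83, a reading with the scatter of its points.

In the first instants both substrates are full, so the excess is s minus one over s plus one, 29.4 %. Then the left-handed substrate thins faster, since s is above one, and the excess erodes. For the middle I take gamma's converted fraction 15.7 % at 80.0 min and a second-order law, pair times partner, which gives 0.00306 /M/min. Autumn then reaches a fraction 0.300 of the pair, and noon 0.362. As a shortcut I set q to the unreacted fraction raised to the power 2/(1+s), and the excess is q minus r over the total reacted. That gives 24.9 % for autumn and 23.8 % for noon, with 20.9 % at the ceiling. The gap of 1.1 percentage points is smaller than the margin.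

The forecast says neither, with 25 % for autumn (21 % to 29 %) and 24 % for noon (20 % to 28 %), because “the product excess erodes slightly”.

The flasks give 26.0 % for autumn and 24.9 % for noon, so the answer is neither.

    coupling partner + free catalyst + left-handed substrate → free catalyst + left-handed product (k = 130 /M²/h)
    coupling partner + free catalyst + right-handed substrate → free catalyst + right-handed product (k = 69.0 /M²/h)
    coupling partner + protic impurity → quenched reagent (k = 170 /M/h)
    free catalyst ⇌ dormant form (K = 0.860, k = 8.60 /h)
    coupling partner + free catalyst → spent catalyst (k = 0.0750 /M/h)

Partner lost to the quenched reagent or to spent catalyst makes no difference to the autumn excess. With 78.2 % of autumn's right-handed substrate left, s gives 25.0 % against the flask's 26.0 %. In the neighbour charged with 3.0 M of partner, 35.3 % of the right-handed substrate is left, s gives 13.7 %, and that flask ends at 14.1 %.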